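- Target at 30 h is what you ask for, and I reckon it through the pool: target plus substrate, as a fraction of the charge.
- If the pool is lost at a rate that goes as charge times pool squared, a second-order rate law, it integrates to: 1 over pool = 1 + constant × charge × time.
- The north and east runs at 30 h read 0.290 L mol⁻¹ h⁻¹ on average for the pool constant, the rise of the reciprocal pool per unit of charge and per hour.
- The north-east run reads 0.166 L mol⁻¹ h⁻¹, less than that, so I don't carry the rule up to Thursday's.
- For Friday's, at 0.10 M, I get a pool of 53.4 %. Its charge lies near the north run's 0.075 M, so I borrow that run's target share, 75.4 %, and my own number is 40.3 % of target.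
- Your forecast gives Friday's > Tuesday's > Monday's > Saturday's > Thursday's, with 41 % first and 3 % last, on the ground that target “yield falls strongly with loading, so its loss is of higher order”. Its first figure stands above my own number and comes from its own reckoning.

| flask | substrate | remark | time |
|---|---|---|---|
| north | 0.075 M | run made earlier |  |
| east | 0.32 M | run made earlier |  |
| north-east | 0.98 M | run made earlier |  |
| Thursday's | 1.2 M |  | 30 h |
| Saturday's | 0.40 M |  | 30 h |
| Monday's | 0.20 M |  | 30 h |
| Tuesday's | 0.12 M |  | 30 h |
| Friday's | 0.10 M |  | 30 h |

| run | time / h | target / % | substrate / % |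
|---|---|---|---|
| north | 2.50 | 45 | 49 |
| north | 5.00 | 53 | 28 |
| north | 8.00 | 64 | 27 |
| north | 15.0 | 56 | 23 |
| north | 30.0 | 46 | 15 |
| east | 2.50 | 32 | 53 |
| east | 8.00 | 27 | 30 |
| east | 15.0 | 21 | 21 |
| east | 20.0 | 19 | 19 |
| east | 30.0 | 13 | 13 |
| north-east | 2.50 | 18 | 52 |
| north-east | 5.00 | 12 | 39 |
| north-east | 8.00 | 8 | 29 |
| north-east | 15.0 | 3 | 19 |
| north-east | 30.0 | 6 | 11 |

(standard deviation of a reading: 2 percentage points)

- the earlier runs were read with a standard deviation of 2 percentage points

- ranking by amount of target, in percent of the substrate charged, from high to low, at 30 h (Thursday's / Saturday's / Monday's / Tuesday's / Friday's)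
- the amount of target, in percent of the substrate charged of the flask you put first, at 30 h
- the amount of target, in percent of the substrate charged of the flask you put last, at 30 h

The flasks give Friday's > Tuesday's > Monday's > Saturday's > Thursday's, with 38.6 % in Friday's and 2.42 % in Thursday's.

    substrate + target → side product (k = 0.600 L mol⁻¹ h⁻¹)
    substrate ⇌ target + by-product (K = 0.130 M, k = 0.280 h⁻¹)

Friday's pool stands at 56.1 % at 30 h, against my 53.4 %. Friday's target would move by 5 points with the charge at 0.119 M, the time held, or with the reading at 40.8 h, the charge held. For the neighbour of Friday's charged with 0.25 M, the pool constant gives a pool of 31.5 %. That neighbour holds a pool of 31.4 % of its charge at 30 h, and its target stands at 16.0 % of its charge.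

The numbers in the tables are calculated with constants of no real substance; the scatter is artificial.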